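**Retrosynthetic overview**

1. Target ⇐ α-methylenation (enolate Mannich reaction, then elimination) of the saturated cis-lactone bis-isobutyrate ⇐ double acylation of the lactone diol.
2. cis-Fused γ-lactone (second ring formed) ⇐ hydroxyl-directed anti reduction and lactonisation of a hydroxy keto ester ⇐ face-selective hydrogenation/O-debenzylation of a glyoxylate-derived alkylidene on the cyclohexenone.
3. Cyclohexenone (first ring formed; tetrasubstituted C=C and the ring O-stereocentre) ⇐ Rh(I)-catalysed diastereoselective two-carbon ring expansion of a 1-allenyl-3-(benzyloxy)cyclobutanol (β-carbon elimination, then carbometalation of the allenyl ketone).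
4. Allenyl cyclobutanol ⇐ SE2′ addition of a propargyl-titanium reagent, made from the chiral 2-alkyne, to 3-(benzyloxy)cyclobutanone.
5. Chiral 2-alkyne ⇐ SN2 (inversion) of 1-propynyllithium on (R)-pent-4-en-2-yl tosylate, then hydroboration–oxidation and silylation.

Assumption: the O-benzyl group of commercial 3-(benzyloxy)cyclobutan-1-one is treated as a protecting group of 3-hydroxycyclobutanone (it is removed in step 8).

**Step 1**
Reactants: 1 (R)-pent-4-en-2-ol
Product: 2 (R)-pent-4-en-2-yl 4-methylbenzenesulfonate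
Conditions: TsCl, pyridine, DMAP (cat.), 0 °C → rt
Reagents that add atoms: 4-toluenesulfonyl chloride, Cc1ccc(cc1)S(=O)(=O)Cl
Why: Sulfonylation takes place at oxygen only, so the carbinol configuration is retained while the hydroxyl becomes a leaving group (tosylation).

**Step 2**
Reactants: 2 (R)-pent-4-en-2-yl 4-methylbenzenesulfonate; 3 prop-1-yn-1-yllithium
Product: 4 (S)-4-methylhept-1-en-5-yne
Conditions: THF/DMPU (4:1), 0 °C → rt
Reagents that add atoms: none
Why: The acetylide displaces the secondary tosylate by SN2 with inversion in a dipolar aprotic medium, which sets the (S) methyl-bearing stereocentre of the side chain (acetylide alkylation).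

**Step 3**
Reactants: 4 (S)-4-methylhept-1-en-5-yne
Product: 6 (S)-4-methylhept-5-yn-1-ol, via alkylborane 5 (not isolated)
Conditions: 9-BBN, THF, 0 °C → rt; then aq. NaOH, H2O2, 0 °C
Reagents that add atoms: hydrogen peroxide, OO
Why: 9-BBN adds anti-Markovnikov to the terminal alkene far faster than to the internal alkyne, and oxidation gives the primary alcohol without touching the stereocentre (hydroboration–oxidation).

**Step 4**
Reactants: 6 (S)-4-methylhept-5-yn-1-ol
Product: 7 tert-butyl(dimethyl){[(4S)-4-methylhept-5-yn-1-yl]oxy}silane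
Conditions: TBSCl, imidazole, DMF, rt
Reagents that add atoms: tert-butyldimethylsilyl chloride, CC(C)(C)[Si](C)(C)Cl
Why: Silylation protects the primary alcohol against the organolithium and titanium reagents of step 5 (silyl ether formation).

**Step 5**
Reactants: 7 tert-butyl(dimethyl){[(4S)-4-methylhept-5-yn-1-yl]oxy}silane; 8 3-(benzyloxy)cyclobutan-1-one
Product: 11 cis-3-(benzyloxy)-1-[(4S)-7-{[tert-butyl(dimethyl)silyl]oxy}-4-methylhepta-1,2-dien-3-yl]cyclobutan-1-ol (OH and OBn on the same face), via propargyllithium 9 (not isolated), via propargyltitanium 10 (not isolated)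
Conditions: s-BuLi, THF, −78 → −30 °C; ClTi(OiPr)3, −78 °C; then 8, −78 → −20 °C; aq. NH4Cl
Reagents that add atoms: none
Why: s-BuLi deprotonates the propargylic methyl group, titanium settles on that unhindered CH2 terminus and the reagent adds to the strained ketone through its γ-carbon (SE2′, propargyl-titanium allenylation) to give the α-allenic tertiary alcohol; attack anti to the benzyloxy group gives the cis cyclobutanol, and the minor trans isomer is removed by chromatography.

**Step 6**
Reactants: 11 cis-3-(benzyloxy)-1-[(4S)-7-{[tert-butyl(dimethyl)silyl]oxy}-4-methylhepta-1,2-dien-3-yl]cyclobutan-1-ol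
Product: 12 (5R)-5-(benzyloxy)-2-[(2S)-5-{[tert-butyl(dimethyl)silyl]oxy}pentan-2-yl]-3-methylcyclohex-2-en-1-one
Conditions: [Rh(OH)(cod)]2 (2.5 mol %), (R)-DTBM-SEGPHOS (6 mol %), toluene, 80 °C
Reagents that add atoms: none
Why: Proposed new method: the Rh(I) alkoxide of the tertiary cyclobutanol undergoes ligand-controlled β-carbon elimination of one of the two diastereotopic ring C–C bonds (strain release), the resulting primary alkyl–Rh adds to the central carbon of the adjacent allenyl ketone (six-membered carbometalation, expected to outrun β-H and β-alkoxide elimination because the allene is held next to rhodium), and protonation of the oxa-π-allyl rhodium at the allene terminus by the next substrate alcohol releases the 2-alkyl-3-methylcyclohex-2-enone, so the ring, the tetrasubstituted alkene and the (5R) benzyloxy stereocentre are set in one two-carbon ring expansion (the ligand antipode is assigned by analogy and would be confirmed on the first run); the closest known reaction type is the Rh(I)/bisphosphine-catalysed enantioselective β-carbon-elimination ring expansion of 3,3-disubstituted 1-allenylcyclobutanols to cyclohexenones with quaternary centres, here extended to a 3-alkoxy, 3-monosubstituted cyclobutanol that leaves a tertiary ether stereocentre and to an allene carrying an α-branched stereogenic alkyl group.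

**Step 7**
Reactants: 12 (5R)-5-(benzyloxy)-2-[(2S)-5-{[tert-butyl(dimethyl)silyl]oxy}pentan-2-yl]-3-methylcyclohex-2-en-1-one; 13 ethyl glyoxylate
Product: 17 ethyl (2E)-2-[(6R)-6-(benzyloxy)-3-[(2S)-5-{[tert-butyl(dimethyl)silyl]oxy}pentan-2-yl]-4-methyl-2-oxocyclohex-3-en-1-ylidene]acetate, via lithium enolate 14 (not isolated), via lithium aldolate 15 (not isolated), via aldol mesylate 16 (not isolated)
Conditions: LDA, THF, −78 °C; 13 (freshly distilled), −78 °C; then MsCl, Et3N, −78 → 0 °C
Reagents that add atoms: none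
Why: LDA deprotonates the α′-CH2 kinetically at −78 °C (cold enough that the β-benzyloxy enolate does not eliminate), the enolate adds to the aldehyde and mesylation/E1cB gives the conjugated (E)-alkylidene (aldol condensation), so no stereocentre has to be controlled here.

**Step 8**
Reactants: 17 ethyl (2E)-2-[(6R)-6-(benzyloxy)-3-[(2S)-5-{[tert-butyl(dimethyl)silyl]oxy}pentan-2-yl]-4-methyl-2-oxocyclohex-3-en-1-ylidene]acetate
Product: 19 ethyl 2-[(1R,6R)-3-[(2S)-5-{[tert-butyl(dimethyl)silyl]oxy}pentan-2-yl]-6-hydroxy-4-methyl-2-oxocyclohex-3-en-1-yl]acetate, via saturated keto ester 18 (not isolated)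
Conditions: H2 (1 atm), 10 % Pd/C, EtOAc/EtOH, rt; filtered and used at once
Reagents that add atoms: none
Why: A(1,3) strain with the ester-bearing alkylidene forces the adjacent benzyloxy group pseudoaxial, so Pd delivers H2 to the exocyclic alkene from the opposite face and the new ring stereocentre carries its CH2CO2Et arm cis to the oxygen; the benzyl ether is then hydrogenolysed while the tetrasubstituted enone survives (catalytic hydrogenation/hydrogenolysis).

**Step 9**
Reactants: 19 ethyl 2-[(1R,6R)-3-[(2S)-5-{[tert-butyl(dimethyl)silyl]oxy}pentan-2-yl]-6-hydroxy-4-methyl-2-oxocyclohex-3-en-1-yl]acetate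
Product: 21 (3aS,4S,7aR)-4-hydroxy-5-[(2S)-5-hydroxypentan-2-yl]-6-methyl-3a,4,7,7a-tetrahydro-1-benzofuran-2(3H)-one, via anti-diol ester 20 (not isolated)
Conditions: Me4NBH(OAc)3, MeCN/AcOH (1:1), −30 °C; then CSA (10 mol %), MeOH, 0 °C → rt
Reagents that add atoms: none
Why: The triacetoxyborohydride binds the free ring hydroxyl and delivers hydride intramolecularly to the same face of the enone carbonyl, giving the 1,3-anti diol with the new carbinol (4S in the lactone) trans to the side arm (hydroxyl-directed Evans–Saksena reduction); mild acid then removes the primary silyl ether and closes the cis-fused γ-lactone on the hydroxyl syn to the arm, in preference to the strained trans-fused lactone on the new anti hydroxyl (lactonisation).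

**Step 10**
Reactants: 21 (3aS,4S,7aR)-4-hydroxy-5-[(2S)-5-hydroxypentan-2-yl]-6-methyl-3a,4,7,7a-tetrahydro-1-benzofuran-2(3H)-one; 22 2-methylpropanoyl chloride (2.5 equiv in total, two of which are incorporated)
Product: 23 (3aR,4S,7aR)-6-methyl-5-[(2S)-5-(2-methylpropanoyloxy)pentan-2-yl]-2-oxo-2,3,3a,4,7,7a-hexahydro-1-benzofuran-4-yl 2-methylpropanoate
Conditions: 22 (2.5 equiv), pyridine, DMAP (cat.), CH2Cl2, 0 °C → rt
Reagents that add atoms: 2-methylpropanoyl chloride (the second equivalent of 22, for the second hydroxyl), CC(C)C(Cl)=O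
Why: DMAP-catalysed acylation esterifies the primary hydroxyl with one equivalent of the acid chloride and the secondary allylic hydroxyl with a second, each with retention at carbon (double esterification).

**Step 11**
Reactants: 23 (3aR,4S,7aR)-6-methyl-5-[(2S)-5-(2-methylpropanoyloxy)pentan-2-yl]-2-oxo-2,3,3a,4,7,7a-hexahydro-1-benzofuran-4-yl 2-methylpropanoate
Product: 27 (3aR,4S,7aR)-6-methyl-3-methylidene-5-[(2S)-5-(2-methylpropanoyloxy)pentan-2-yl]-2-oxo-2,3,3a,4,7,7a-hexahydro-1-benzofuran-4-yl 2-methylpropanoate, via lactone enolate 24 (not isolated), via Mannich base 25 (not isolated), via ammonium iodide 26 (not isolated)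
Conditions: LDA (1.1 equiv), THF, −78 °C; Eschenmoser's salt, −78 → 0 °C; then MeI, CH2Cl2/MeOH, rt; aq. NaHCO3
Reagents that add atoms: N,N-dimethylmethyleneiminium iodide (Eschenmoser's salt), C=[N+](C)C.[I-]
Why: The lactone CH2 is the most readily enolised position (each isobutyrate has only one hindered, less acidic α-H), so its lithium enolate reacts with Eschenmoser's salt and N-methylation/E1cB loss of trimethylamine leaves the exocyclic methylene (Mannich α-methylenation) without touching any stereocentre.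

**Compound list**

1 | (R)-pent-4-en-2-ol | C[C@@H](O)CC=C | starting material
2 | (R)-pent-4-en-2-yl 4-methylbenzenesulfonate | Cc1ccc(cc1)S(=O)(=O)O[C@H](C)CC=C | intermediate
3 | prop-1-yn-1-yllithium | [Li]C#CC | starting material
4 | (S)-4-methylhept-1-en-5-yne | CC#C[C@@H](C)CC=C | intermediate
5 | 9-[(4S)-4-methylhept-5-yn-1-yl]-9-borabicyclo[3.3.1]nonane | CC#C[C@@H](C)CCCB1C2CCCC1CCC2 | intermediate (not isolated)
6 | (S)-4-methylhept-5-yn-1-ol | CC#C[C@@H](C)CCCO | intermediate
7 | tert-butyl(dimethyl){[(4S)-4-methylhept-5-yn-1-yl]oxy}silane | CC#C[C@@H](C)CCCO[Si](C)(C)C(C)(C)C | intermediate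
8 | 3-(benzyloxy)cyclobutan-1-one | O=C1CC(OCc2ccccc2)C1 | starting material
9 | [(4S)-7-{[tert-butyl(dimethyl)silyl]oxy}-4-methylhept-2-yn-1-yl]lithium | [Li]CC#C[C@@H](C)CCCO[Si](C)(C)C(C)(C)C | intermediate (not isolated)
10 | [(4S)-7-{[tert-butyl(dimethyl)silyl]oxy}-4-methylhept-2-yn-1-yl]tri(propan-2-yloxy)titanium | CC(C)O[Ti](OC(C)C)(OC(C)C)CC#C[C@@H](C)CCCO[Si](C)(C)C(C)(C)C | intermediate (not isolated)
11 | cis-3-(benzyloxy)-1-[(4S)-7-{[tert-butyl(dimethyl)silyl]oxy}-4-methylhepta-1,2-dien-3-yl]cyclobutan-1-ol | O[C@]1(C(=C=C)[C@@H](C)CCCO[Si](C)(C)C(C)(C)C)C[C@H](OCc2ccccc2)C1 | intermediate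
12 | (5R)-5-(benzyloxy)-2-[(2S)-5-{[tert-butyl(dimethyl)silyl]oxy}pentan-2-yl]-3-methylcyclohex-2-en-1-one | O=C1C[C@H](OCc2ccccc2)CC(C)=C1[C@@H](C)CCCO[Si](C)(C)C(C)(C)C | intermediate
13 | ethyl glyoxylate (ethyl 2-oxoacetate) | CCOC(=O)C=O | starting material
14 | lithium (3R)-3-(benzyloxy)-6-[(2S)-5-{[tert-butyl(dimethyl)silyl]oxy}pentan-2-yl]-5-methylcyclohexa-1,5-dien-1-olate | [Li]OC1=C[C@H](OCc2ccccc2)CC(C)=C1[C@@H](C)CCCO[Si](C)(C)C(C)(C)C | intermediate (not isolated)
15 | lithium alkoxide of ethyl 2-[(6R)-6-(benzyloxy)-3-[(2S)-5-{[tert-butyl(dimethyl)silyl]oxy}pentan-2-yl]-4-methyl-2-oxocyclohex-3-en-1-yl]-2-hydroxyacetate (epimers at the two new centres) | CCOC(=O)C(O[Li])C1[C@H](OCc2ccccc2)CC(C)=C([C@@H](C)CCCO[Si](C)(C)C(C)(C)C)C1=O | intermediate (not isolated)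
16 | ethyl 2-[(6R)-6-(benzyloxy)-3-[(2S)-5-{[tert-butyl(dimethyl)silyl]oxy}pentan-2-yl]-4-methyl-2-oxocyclohex-3-en-1-yl]-2-[(methylsulfonyl)oxy]acetate (epimers) | CCOC(=O)C(OS(C)(=O)=O)C1[C@H](OCc2ccccc2)CC(C)=C([C@@H](C)CCCO[Si](C)(C)C(C)(C)C)C1=O | intermediate (not isolated)
17 | ethyl (2E)-2-[(6R)-6-(benzyloxy)-3-[(2S)-5-{[tert-butyl(dimethyl)silyl]oxy}pentan-2-yl]-4-methyl-2-oxocyclohex-3-en-1-ylidene]acetate | CCOC(=O)/C=C1\[C@H](OCc2ccccc2)CC(C)=C([C@@H](C)CCCO[Si](C)(C)C(C)(C)C)C1=O | intermediate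
18 | ethyl 2-[(1R,6R)-6-(benzyloxy)-3-[(2S)-5-{[tert-butyl(dimethyl)silyl]oxy}pentan-2-yl]-4-methyl-2-oxocyclohex-3-en-1-yl]acetate | CCOC(=O)C[C@@H]1[C@H](OCc2ccccc2)CC(C)=C([C@@H](C)CCCO[Si](C)(C)C(C)(C)C)C1=O | intermediate (not isolated)
19 | ethyl 2-[(1R,6R)-3-[(2S)-5-{[tert-butyl(dimethyl)silyl]oxy}pentan-2-yl]-6-hydroxy-4-methyl-2-oxocyclohex-3-en-1-yl]acetate | CCOC(=O)C[C@@H]1[C@H](O)CC(C)=C([C@@H](C)CCCO[Si](C)(C)C(C)(C)C)C1=O | intermediate
20 | ethyl 2-[(1R,2S,6R)-3-[(2S)-5-{[tert-butyl(dimethyl)silyl]oxy}pentan-2-yl]-2,6-dihydroxy-4-methylcyclohex-3-en-1-yl]acetate | CCOC(=O)C[C@@H]1[C@H](O)CC(C)=C([C@@H](C)CCCO[Si](C)(C)C(C)(C)C)[C@H]1O | intermediate (not isolated)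
21 | (3aS,4S,7aR)-4-hydroxy-5-[(2S)-5-hydroxypentan-2-yl]-6-methyl-3a,4,7,7a-tetrahydro-1-benzofuran-2(3H)-one | C1C(=O)O[C@@H]2CC(C)=C([C@@H](C)CCCO)[C@@H](O)[C@H]12 | intermediate
22 | 2-methylpropanoyl chloride (isobutyryl chloride) | CC(C)C(Cl)=O | starting material
23 | (3aR,4S,7aR)-6-methyl-5-[(2S)-5-(2-methylpropanoyloxy)pentan-2-yl]-2-oxo-2,3,3a,4,7,7a-hexahydro-1-benzofuran-4-yl 2-methylpropanoate | C1C(=O)O[C@@H]2CC(C)=C([C@@H](C)CCCOC(=O)C(C)C)[C@@H](OC(=O)C(C)C)[C@H]12 | intermediate
24 | lithium enolate of 23 (lithium 3a,4,7,7a-tetrahydro-1-benzofuran-2-olate) | C1=C(O[Li])O[C@@H]2CC(C)=C([C@@H](C)CCCOC(=O)C(C)C)[C@@H](OC(=O)C(C)C)[C@H]12 | intermediate (not isolated)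
25 | 3-[(dimethylamino)methyl] derivative of 23 (C3 epimers) | CN(C)CC1C(=O)O[C@@H]2CC(C)=C([C@@H](C)CCCOC(=O)C(C)C)[C@@H](OC(=O)C(C)C)[C@H]12 | intermediate (not isolated)
26 | 3-[(trimethylammonio)methyl] derivative of 23, iodide | C[N+](C)(C)CC1C(=O)O[C@@H]2CC(C)=C([C@@H](C)CCCOC(=O)C(C)C)[C@@H](OC(=O)C(C)C)[C@H]12.[I-] | intermediate (not isolated)
27 | (3aR,4S,7aR)-6-methyl-3-methylidene-5-[(2S)-5-(2-methylpropanoyloxy)pentan-2-yl]-2-oxo-2,3,3a,4,7,7a-hexahydro-1-benzofuran-4-yl 2-methylpropanoate | C=C1C(=O)O[C@@H]2CC(C)=C([C@@H](C)CCCOC(=O)C(C)C)[C@@H](OC(=O)C(C)C)[C@H]12 | target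

**Totals**

Total step count: 11. Longest linear sequence: 11 steps (1 → 27); 3, 8, 13 and 22 are bought.

**Three steps most likely to fail**

Step 5 (the ambident propargyl/allenyl metal may bond through its CH2 end to give the homopropargylic alcohol, or give poor cis/trans control). The fallback sets out from 9 and comes back at 11. The lithiated alkyne 9 is quenched with Me3SiCl to give the isolable propargylsilane tert-butyl(dimethyl){[(4S)-4-methyl-7-(trimethylsilyl)hept-5-yn-1-yl]oxy}silane F1. F1 is then added to 8 with TiCl4 in CH2Cl2 at −78 °C. This Lewis-acid-mediated anti-SE2′ (Hosomi–Sakurai-type) allenylation can only form the C–C bond at the γ-carbon, and the cis alcohol 11 is again purified by chromatography.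

Step 6 (the proposed new ring expansion; β-hydride or β-alkoxide elimination of the alkyl–rhodium, or weak catalyst control, could defeat it). The fallback uses known chemistry only, sets out from 10 (made from 7 as in step 5) and comes back at 12. Commercial (S)-4-chloro-3-hydroxybutanenitrile is O-benzylated (benzyl trichloroacetimidate, TfOH cat.) to (S)-3-(benzyloxy)-4-chlorobutanenitrile F2. Finkelstein exchange (NaI, butanone, reflux) gives (S)-3-(benzyloxy)-4-iodobutanenitrile F3, and DIBAL-H at −78 °C with acidic work-up gives (S)-3-(benzyloxy)-4-iodobutanal F4. The titanium reagent 10 adds to this aldehyde by the same SE2′ path to give the α-allenic alcohol (2S,6S)-2-(benzyloxy)-9-{[tert-butyl(dimethyl)silyl]oxy}-5-ethenylidene-1-iodo-6-methylnonan-4-ol F5. Dess–Martin oxidation gives the allenyl ketone (2S,6S)-2-(benzyloxy)-9-{[tert-butyl(dimethyl)silyl]oxy}-5-ethenylidene-1-iodo-6-methylnonan-4-one F6. Bu3SnH/AIBN (slow addition, benzene, 80 °C) then closes the six-membered ring by addition of the primary radical to the central allene carbon (the enone β-position) and hydrogen transfer, giving 12; any β,γ-unsaturated isomer is conjugated on silica with a trace of Et3N. Here the ring oxygen stereocentre comes from the chiral pool instead of the catalyst.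

Step 9 (the directed reduction needs the free hydroxy ketone; 19 may lactonise first, after which the hydroxyl can no longer steer the hydride). The fallback sets out from 19 and comes back at 23. Compound 19 is deliberately lactonised and desilylated (CSA, MeOH) to the keto lactone (3aR,7aR)-5-[(2S)-5-hydroxypentan-2-yl]-6-methyl-3,3a,7,7a-tetrahydro-1-benzofuran-2,4-dione F7. L-Selectride (THF, −78 °C) attacks from the convex face opposite the lactone ring and gives the all-cis diol (3aS,4R,7aR)-4-hydroxy-5-[(2S)-5-hydroxypentan-2-yl]-6-methyl-3a,4,7,7a-tetrahydro-1-benzofuran-2(3H)-one F8. A double Mitsunobu reaction with isobutyric acid (PPh3, DIAD, toluene) esterifies the primary alcohol and esterifies the ring alcohol with SN2 inversion, which gives 23.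

**Further compounds**

F1 | step 5 | tert-butyl(dimethyl){[(4S)-4-methyl-7-(trimethylsilyl)hept-5-yn-1-yl]oxy}silane | C[Si](C)(C)CC#C[C@@H](C)CCCO[Si](C)(C)C(C)(C)C
F2 | step 6 | (S)-3-(benzyloxy)-4-chlorobutanenitrile | N#CC[C@H](OCc1ccccc1)CCl
F3 | step 6 | (S)-3-(benzyloxy)-4-iodobutanenitrile | N#CC[C@H](OCc1ccccc1)CI
F4 | step 6 | (S)-3-(benzyloxy)-4-iodobutanal | O=CC[C@H](OCc1ccccc1)CI
F5 | step 6 | (2S,6S)-2-(benzyloxy)-9-{[tert-butyl(dimethyl)silyl]oxy}-5-ethenylidene-1-iodo-6-methylnonan-4-ol (C4 epimers) | OC(C[C@H](OCc1ccccc1)CI)C(=C=C)[C@@H](C)CCCO[Si](C)(C)C(C)(C)C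
F6 | step 6 | (2S,6S)-2-(benzyloxy)-9-{[tert-butyl(dimethyl)silyl]oxy}-5-ethenylidene-1-iodo-6-methylnonan-4-one | O=C(C[C@H](OCc1ccccc1)CI)C(=C=C)[C@@H](C)CCCO[Si](C)(C)C(C)(C)C
F7 | step 9 | (3aR,7aR)-5-[(2S)-5-hydroxypentan-2-yl]-6-methyl-3,3a,7,7a-tetrahydro-1-benzofuran-2,4-dione | C1C(=O)O[C@@H]2CC(C)=C([C@@H](C)CCCO)C(=O)[C@H]12
F8 | step 9 | (3aS,4R,7aR)-4-hydroxy-5-[(2S)-5-hydroxypentan-2-yl]-6-methyl-3a,4,7,7a-tetrahydro-1-benzofuran-2(3H)-one | C1C(=O)O[C@@H]2CC(C)=C([C@@H](C)CCCO)[C@H](O)[C@H]12
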